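Ring C (O1, C2, C3, C4, C4a, C8a) is assembled as a formal hetero-[4+2]: the aldehyde O1=C2 of ring B adds across C3 and C8a of a ring-A ketone. The feature used is that the aryl ether carbon C8a sits ortho to C4a, so a temporary carbonyl at C4 both turns C3 into an enol-silane nucleophile and activates a C8a–F bond for ipso-substitution. In one flask, a catalytic asymmetric Mukaiyama aldol (C2–C3) and a fluoride-triggered cyclisation (O1–C8a) convert an acyclic 2-fluoroaryl α-benzyloxy enol silane and 4-benzyloxybenzaldehyde into the 2,3-cis flavanone. The C4 carbonyl is later reduced and ionised, and piceatannol adds trans to the 3-OH.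

Key step: step 3

Remarks
- Atom labels follow flavan numbering (O1, C2, C3, C4, C4a, C8a); ring A is the fused benzene ring, ring B the 4-hydroxyphenyl group, ring C the pyran.
- Assumption: the (acyloxy)borane made from natural (2R,3R)-tartaric acid is taken to direct enol silanes to the re face of aromatic aldehydes. The si-face attack needed for (2R) is therefore assigned to the catalyst from (2S,3S)-tartaric acid; the antipodal catalyst would be used if the sense proved opposite.

Step 1
Reactants: 1 4-(benzyloxy)-1-bromo-2-fluorobenzene; 2 2-(benzyloxy)-N-methoxy-N-methylacetamide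
Product: 4 2-(benzyloxy)-1-[4-(benzyloxy)-2-fluorophenyl]ethan-1-one, via arylmagnesium chloride 3 (not isolated)
Conditions: iPrMgCl·LiCl (1.1 equiv), THF, 0 °C to rt; then 2, −20 to 0 °C; aq NH4Cl
Reagents that add atoms: isopropylmagnesium chloride–lithium chloride, CC(C)[Mg]Cl.[Li+].[Cl-] (its MgCl is found in intermediate 3 only)
Why: Bromine–magnesium exchange with the turbo-Grignard reagent should be faster than loss of fluoride from the ortho-fluoroaryl magnesium species at or below room temperature, and the chelated tetrahedral adduct of the Weinreb ketone synthesis prevents over-addition.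

Step 2
Reactants: 4 2-(benzyloxy)-1-[4-(benzyloxy)-2-fluorophenyl]ethan-1-one
Product: 5 (Z)-{[2-(benzyloxy)-1-[4-(benzyloxy)-2-fluorophenyl]ethenyl]oxy}trimethylsilane
Conditions: TMSOTf (1.2 equiv), Et3N (1.5 equiv), CH2Cl2, 0 °C; non-aqueous work-up (pentane, filtration), used directly
Reagents that add atoms: trimethylsilyl trifluoromethanesulfonate, C[Si](C)(C)OS(=O)(=O)C(F)(F)F
Why: Soft enolisation (silyl triflate and amine) at the only enolisable position should give the enol silane, the Z isomer being expected because the aryl group avoids the benzyloxy substituent, and the geometry is not decisive for step 3.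

Step 3
Reactants: 5 (Z)-{[2-(benzyloxy)-1-[4-(benzyloxy)-2-fluorophenyl]ethenyl]oxy}trimethylsilane; 6 4-(benzyloxy)benzaldehyde
Product: 8 (2R,3S)-3,7-bis(benzyloxy)-2-[4-(benzyloxy)phenyl]-2,3-dihydro-4H-chromen-4-one (2,3-cis), via silyl aldolate 7 (not isolated)
Conditions: 5 (1.2 equiv), 6 (1.0 equiv), chiral (acyloxy)borane made in situ from (2S,3S)-2-O-(2,6-diisopropoxybenzoyl)tartaric acid and BH3·THF (20 mol %), EtCN, −78 °C; then, same flask, CsF (2 equiv), 18-crown-6 (0.2 equiv), DMF, −40 to 0 °C
Reagents that add atoms: none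
Why: The boron Lewis acid binds the aldehyde and C3 of the enol silane adds through an open transition state (Mukaiyama aldol, C2–C3), with silicon ending on O1; fluoride then unmasks the O1 alkoxide, which adds to C8a and expels fluoride through a Meisenheimer intermediate (intramolecular SNAr, O1–C8a), the expelled fluoride carrying the desilylation on. The closest known reaction type is the stepwise hetero-Diels–Alder (Mukaiyama aldol, then addition–elimination) of 1-alkoxy-3-silyloxy dienes with aldehydes, here with C8a–F of ring A in the role of the 1-alkoxy terminus. Ring C closes in a 6-exo-trig addition–elimination mode at the aromatic carbon C8a, which the ortho C4 carbonyl activates. C2 is set by the catalyst (attack on the si face of the aldehyde) and C3 by the syn preference of the open transition state, which holds for either enol silane geometry; syn maps onto 2,3-cis because the closure retains both centres. The step needs O1 and not O3 to be arylated, which the benzyl ether on O3 secures, and it needs the kinetic cis isomer to survive, which the low temperature and the absence of a stoichiometric strong base are meant to secure.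

Step 4
Reactants: 8 (2R,3S)-3,7-bis(benzyloxy)-2-[4-(benzyloxy)phenyl]-2,3-dihydro-4H-chromen-4-one
Product: 9 (2R,3S)-3,7-dihydroxy-2-(4-hydroxyphenyl)-2,3-dihydro-4H-chromen-4-one (2,3-cis)
Conditions: H2 (1 atm), 10% Pd/C, EtOAc–EtOH, rt; filtered and used without chromatography
Reagents that add atoms: none
Why: Hydrogenolysis of the three benzyl ethers over Pd/C should be faster than reduction of the electron-rich aryl ketone or cleavage of the cyclic benzylic C2–O1 bond, and the neutral medium leaves the cis stereocentres untouched.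

Step 5
Reactants: 9 (2R,3S)-3,7-dihydroxy-2-(4-hydroxyphenyl)-2,3-dihydro-4H-chromen-4-one
Product: 10 (2R,3R,4R)-2-(4-hydroxyphenyl)chromane-3,4,7-triol (2,3-cis-3,4-cis flavan-3,4-diol)
Conditions: NaBH4 (excess), EtOH, 0 °C to rt; AcOH to pH 6–7, EtOAc extraction; used directly
Reagents that add atoms: none
Why: Borohydride reduction of a free dihydroflavonol gives the flavan-3,4-diol, hydride being expected to add to C4 anti to the axial 3-OH (3,4-cis), although the C4 configuration is erased in step 6.

Step 6
Reactants: 10 (2R,3R,4R)-2-(4-hydroxyphenyl)chromane-3,4,7-triol; 11 piceatannol, (E)-4-[2-(3,5-dihydroxyphenyl)ethenyl]benzene-1,2-diol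
Product: 12 (2R,3R,4R)-4-{2-[(E)-2-(3,4-dihydroxyphenyl)ethenyl]-4,6-dihydroxyphenyl}-2-(4-hydroxyphenyl)chromane-3,7-diol (target)
Conditions: 11 (4 equiv), 0.1 M HCl in H2O–EtOH (1:1), rt, N2, dark; excess 11 recovered by chromatography (Sephadex LH-20)
Reagents that add atoms: none
Why: Mild acid ionises the 4-OH to a benzylic cation stabilised by the para 7-OH, and the resorcinol ring of piceatannol should attack it in a Friedel–Crafts alkylation through the ring carbon ortho to the styryl group and para to a hydroxyl, from the face anti to the 3-OH and the ring-B substituent, which sets (4R) and the 3,4-trans relation.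

Compound list
1 | 4-(benzyloxy)-1-bromo-2-fluorobenzene | Fc1cc(OCc2ccccc2)ccc1Br | starting material
2 | 2-(benzyloxy)-N-methoxy-N-methylacetamide | CON(C)C(=O)COCc1ccccc1 | starting material
3 | [4-(benzyloxy)-2-fluorophenyl]magnesium chloride (LiCl complex) | Fc1cc(OCc2ccccc2)ccc1[Mg]Cl | intermediate (not isolated)
4 | 2-(benzyloxy)-1-[4-(benzyloxy)-2-fluorophenyl]ethan-1-one | O=C(COCc1ccccc1)c1ccc(OCc2ccccc2)cc1F | intermediate
5 | (Z)-{[2-(benzyloxy)-1-[4-(benzyloxy)-2-fluorophenyl]ethenyl]oxy}trimethylsilane | C[Si](C)(C)O/C(=C\OCc1ccccc1)c1ccc(OCc2ccccc2)cc1F | intermediate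
6 | 4-(benzyloxy)benzaldehyde | O=Cc1ccc(OCc2ccccc2)cc1 | starting material
7 | (2S,3R)-2-(benzyloxy)-1-[4-(benzyloxy)-2-fluorophenyl]-3-[4-(benzyloxy)phenyl]-3-[(trimethylsilyl)oxy]propan-1-one (syn silyl aldolate) | c1ccc(COc2ccc([C@@H](O[Si](C)(C)C)[C@H](OCc3ccccc3)C(=O)c3ccc(OCc4ccccc4)cc3F)cc2)cc1 | intermediate (not isolated)
8 | (2R,3S)-3,7-bis(benzyloxy)-2-[4-(benzyloxy)phenyl]-2,3-dihydro-4H-chromen-4-one (2,3-cis) | c1ccc(COc2ccc([C@H]3Oc4cc(OCc5ccccc5)ccc4C(=O)[C@H]3OCc3ccccc3)cc2)cc1 | intermediate
9 | (2R,3S)-3,7-dihydroxy-2-(4-hydroxyphenyl)-2,3-dihydro-4H-chromen-4-one (2,3-cis) | Oc1ccc([C@H]2Oc3cc(O)ccc3C(=O)[C@H]2O)cc1 | intermediate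
10 | (2R,3R,4R)-2-(4-hydroxyphenyl)chromane-3,4,7-triol (2,3-cis-3,4-cis) | Oc1ccc([C@H]2Oc3cc(O)ccc3[C@@H](O)[C@H]2O)cc1 | intermediate
11 | piceatannol, (E)-4-[2-(3,5-dihydroxyphenyl)ethenyl]benzene-1,2-diol | Oc1cc(O)cc(/C=C/c2ccc(O)c(O)c2)c1 | starting material
12 | (2R,3R,4R)-4-{2-[(E)-2-(3,4-dihydroxyphenyl)ethenyl]-4,6-dihydroxyphenyl}-2-(4-hydroxyphenyl)chromane-3,7-diol | Oc1ccc([C@H]2Oc3cc(O)ccc3[C@H](c3c(O)cc(O)cc3/C=C/c3ccc(O)c(O)c3)[C@H]2O)cc1 | target

Total step count: 6. Longest linear sequence: 6 steps (1 → 4 → 5 → 8 → 9 → 10 → 12).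

Steps most likely to fail

1. Step 3. The borane-catalysed addition may show incomplete facial or syn control with an α-benzyloxy enol silane. In addition, the unmasked alkoxide may undergo retro-aldol cleavage, or C3 of the product may epimerise, before or after ring closure, eroding the cis relation and the optical purity. The fallback uses an auxiliary-controlled syn-glycolate aldol and closes the ring as a separate step; it sets out from 6 and comes back at 8. (S)-4-Benzyloxazolidin-2-one is N-acylated with benzyloxyacetyl chloride (n-BuLi, THF, −78 °C) to give (S)-4-benzyl-3-[(benzyloxy)acetyl]oxazolidin-2-one F1. Its Z boron enolate (Bu2BOTf, Et3N, CH2Cl2, −78 °C) adds to 6 in an Evans syn aldol to give (S)-4-benzyl-3-{(2S,3R)-2-(benzyloxy)-3-[4-(benzyloxy)phenyl]-3-hydroxypropanoyl}oxazolidin-2-one F2. Transamination with MeNHOMe·HCl and AlMe3 gives the Weinreb amide (2S,3R)-2-(benzyloxy)-3-[4-(benzyloxy)phenyl]-3-hydroxy-N-methoxy-N-methylpropanamide F3. Addition of the aryl Grignard 3 (made from 1 as in step 1, 2.5 equiv, the first equivalent deprotonating the hydroxyl) gives (2S,3R)-2-(benzyloxy)-1-[4-(benzyloxy)-2-fluorophenyl]-3-[4-(benzyloxy)phenyl]-3-hydroxypropan-1-one F4. F4 is cyclised by intramolecular SNAr (K2CO3, 18-crown-6, DMF, 0 °C), quenched as soon as it is consumed, to give 8.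

2. Step 6. The C4 cation may be attacked at other nucleophilic positions of piceatannol (the ring carbon between the two hydroxyls, the olefin), and the diol may condense with itself under protic acid. The fallback replaces protic ionisation by capture and thiophilic activation; it sets out from 10 and comes back at 12. Compound 10 is treated with benzyl mercaptan (AcOH, EtOH, rt), the thiol adding trans to the 3-OH, to give the stable and purifiable (2R,3S,4S)-4-(benzylsulfanyl)-2-(4-hydroxyphenyl)chromane-3,7-diol F5. F5 is then activated with AgBF4 in THF at 0 °C in the presence of excess 11, releasing the same cation slowly under non-protic conditions, to give 12.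

3. Step 5. Phenoxide formation under the basic borohydride conditions may open ring C or enolise C3 of the free cis-dihydroflavonol, epimerising it to the trans series before reduction is complete. The fallback reduces at the protected stage and deprotects afterwards; it sets out from 8 and comes back at 10. Compound 8 is reduced under Luche conditions (NaBH4, CeCl3·7H2O, MeOH–THF, −40 °C) to give (2R,3R,4R)-3,7-bis(benzyloxy)-2-[4-(benzyloxy)phenyl]chroman-4-ol F6. F6 is debenzylated by hydrogenolysis (H2, 10% Pd/C, EtOAc, solid NaHCO3, rt, stopped at full conversion) to give 10.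

Further compounds
F1 | step 3 | (S)-4-benzyl-3-[(benzyloxy)acetyl]oxazolidin-2-one | O=C(COCc1ccccc1)N1[C@@H](Cc2ccccc2)COC1=O
F2 | step 3 | (S)-4-benzyl-3-{(2S,3R)-2-(benzyloxy)-3-[4-(benzyloxy)phenyl]-3-hydroxypropanoyl}oxazolidin-2-one | O=C([C@@H](OCc1ccccc1)[C@H](O)c1ccc(OCc2ccccc2)cc1)N1[C@@H](Cc2ccccc2)COC1=O
F3 | step 3 | (2S,3R)-2-(benzyloxy)-3-[4-(benzyloxy)phenyl]-3-hydroxy-N-methoxy-N-methylpropanamide | CON(C)C(=O)[C@@H](OCc1ccccc1)[C@H](O)c1ccc(OCc2ccccc2)cc1
F4 | step 3 | (2S,3R)-2-(benzyloxy)-1-[4-(benzyloxy)-2-fluorophenyl]-3-[4-(benzyloxy)phenyl]-3-hydroxypropan-1-one | O=C([C@@H](OCc1ccccc1)[C@H](O)c1ccc(OCc2ccccc2)cc1)c1ccc(OCc2ccccc2)cc1F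
F5 | step 6 | (2R,3S,4S)-4-(benzylsulfanyl)-2-(4-hydroxyphenyl)chromane-3,7-diol | Oc1ccc([C@H]2Oc3cc(O)ccc3[C@H](SCc3ccccc3)[C@H]2O)cc1
F6 | step 5 | (2R,3R,4R)-3,7-bis(benzyloxy)-2-[4-(benzyloxy)phenyl]chroman-4-ol | c1ccc(COc2ccc([C@H]3Oc4cc(OCc5ccccc5)ccc4[C@@H](O)[C@H]3OCc3ccccc3)cc2)cc1
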